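Compound numbers 1–36 are fixed by the steps below and are used throughout; the full list follows the steps.

## Analysis of the target

The target 36 is a drimane joined through C11 to a chlorinated cyclopentenone. Drimane numbering is used: ring A is C1–C5 and C10, ring B is C5–C10, C11 sits on C9, C12 is the methyl on C8, C13 and C14 are on C4, C15 is on C10, and β is the face of C15. The five-membered ring is numbered C1'–C5': C1' is the alkylidene carbon, C2' carries the enol OH, C3' is CH, C4' is C=O and C5' is CHCl. Ring B holds four contiguous stereocentres, C5 (α-H), C10 (β-methyl, quaternary), C9 (β-C11) and C8 (β-OH, α-methyl, fully substituted). C15, C11 and the C8 oxygen therefore share the β face, the ring fusion is trans, and a third fully substituted carbon (C4) sits next to C5. The fifth stereocentre, C5' (R), is separated from the decalin by the planar C11=C1' bond, so the decalin cannot be expected to control it. That double bond has its own fixed geometry (E, with C9 cis to C2'). The sensitive groups are the enolised 1,3-dione (acidic, tautomerising), the cross-conjugated alkylidene (a Michael acceptor that can lose its geometry), the α-chloro ketone (epimerisable, displaceable) and the tertiary axial C8 alcohol. That alcohol dehydrates in strong acid and, in every intermediate with a carbonyl at C11, is the β-hydroxyl of an aldol (retro-aldol, elimination). The difficulty is thus twofold: a crowded ring B with the cis/cis/trans pattern, and a remote C5' centre plus an alkene geometry for which substrate control is not available. The strategy rests on ring B: the pattern C5–C10–C9–C8 with C15, C11 and O8 cis and H5 trans is what an endo [4+2] addition produces. The dienophile is a C9=C10 (E)-alkene with C11 as its carbonyl, the diene is C5=C6–C7=C8 with the oxygen on the outside of C8, and the C1–C4 tether closes ring A in the same event.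

## Retrosynthetic reasoning

36 from 35. The enolised dione and the free C8 alcohol are unmasked last. In 35 the C4' oxygen is an isopropyl vinylogous ester and O8 a triethylsilyl ether; both fall to aqueous acid, so no skeletal bond is cut here. This keeps the acidic, chelating dione out of every metal-mediated step.

35 from 34 from 33. The C5'–Cl bond is cut back to a C5'–OH of opposite configuration, and that to the C5' ketone of 33. Because C5' cannot be controlled from the decalin, it is set by a chiral reducing agent and then transferred to chlorine by a displacement with inversion. C5' is the only carbonyl of 33 that is not a vinylogous ester, which provides the site selectivity.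

33 from 32. The C1'–C2' ring bond is cut, contracting the five-membered ring to the hydroxycyclobutenone 32 with an alkyne at C11≡C1'. The forward reaction is a metal-induced 1,2-acyl shift onto the alkyne. It builds the ring, creates the C11=C1' bond and, by its anti course, places C9 cis to C2'.

32 from 27 and 30. The C1'–C5' bond is cut between an acetylide and the semisquarate 30, which supplies C2'–C5' with the oxygen pattern already in place. 30 comes from 28 by removal of one alkoxy group. The acetylide carbon C1' is the single carbon added to C11 in 27.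

27 back to 21. These are changes at C11 and O8 only: 27 from aldehyde 26, 26 from the bis-silyl ether 25, 25 from diol 24, 24 from hydroxy imide 23, and 23 from 21 by saturation of C6=C7 and loss of benzyl. The auxiliary is removed by reduction and the tertiary alcohol is silylated before C11 reaches the aldehyde level, so that no free β-hydroxy aldehyde appears.

21 from 20. This is the key disconnection: C5–C10 and C8–C9 are cut together, opening both rings to the acyclic trienoyl imide 20. It is chosen over any single-ring closure because it is the only cut that creates all four ring B stereocentres at once from alkene geometries. The oxazolidinone on C11 sets the absolute configuration. The forward reaction must be endo, must use one face of the dienophile, and must tolerate a methyl group on the inside of the diene terminus.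

20 from 17 and 18; 17 from 16 from 15 from 10 and 14. The imide N–C11 bond is cut to the acid, and the C7=C8 enol ether is cut to enal 10 and phosphine oxide 14. A two-stage Horner–Wittig reaction is chosen because the diastereomeric adducts 15 can be separated and each eliminates stereospecifically. This is the only dependable way to place benzyloxy outside and methyl inside.

10 back to 1 and 2. C9=C10 is cut to methyl ketone 8 and phosphonate 5, C5=C6 to aldehyde 4 and 5 again, and C3–C4 to nitrile 1 and chloride 2. The allylic alcohol of 8 and 9 stands in for the enal while the ketone is olefinated, so the two carbonyl ends are never free together.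

## Alternatives that were turned down

Alternative 1: The cut is the C1'–C5' bond of the five-membered ring, made on a finished, silyl-protected drimane that carries the open-chain dichloromethyl ketone A1 with C11=C1' as an alkene. In the forward step a monovalent copper chloride–amine catalyst abstracts one chlorine, the α-keto radical at C5' closes 5-exo onto C1', and the C11 radical takes chlorine back to give the dichloride A2 as C11 epimers. In its favour, chlorine reaches C5' as part of the ring closure, so no substitution at a sensitive allylic carbon is needed. The step is catalytic and redox-neutral, and the C11 chloride is a handle for making the alkene. Against it, C5' is set relative to the silyloxy-bearing C2' of the chain, which must itself be made enantiopure. Elimination of HCl across C11–C1' from a C11 epimer mixture gives no control of the alkylidene geometry and competes with loss of the C5' chloride. C2' must then be oxidised to the dione level next to an α-chloro ketone. The decalin with its four stereocentres still has to be made separately. On chlorine installation this alternative is stronger than the chosen route, whose steps 21 and 22 are among its weakest. The chosen route offers in return one step that forms both carbocycles and all four decalin centres, and a ring expansion (step 20) that fixes the alkene geometry by mechanism.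

Alternative 2: The cut is the C7–C8 bond of ring B, leaving the ring A iodide A3 with an iodoethyl chain on C5 and an α-substituted acetoacetate on C10. In the forward step a divalent samarium reductant turns the primary iodide into a carbon nucleophile that adds to the C8 ketone while the metal is chelated between ketone and ester, giving the hydroxy ester A4. In its favour, chelation places the new hydroxyl cis to the ester, which is the 8β,9β relationship. C9 can equilibrate before closure, the tertiary alcohol is formed free, and C11 is an ester ready for reduction, with no benzyl ether and no hydrogenation. Against it, the ring A precursor with trans-related C5 and quaternary C10 must be made enantioselectively first, so the hardest part of the decalin problem is only moved back. Building A3 also means attaching C9 to the quaternary C10. Chelation asks for an axial oxygen syn to the axial C15, so the steric and chelation effects oppose each other. Only one ring and two centres are formed. For the C8/C9 relationship this alternative is at least as well founded as the cycloaddition. The chosen route offers convergence in its place: both rings and four centres from an acyclic chain, with the absolute configuration taken from a purchasable auxiliary.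

Alternative 3: C8–C9 and O8–C11 are cut together, giving the ring A keto acid A5 (acetic acid chain on C10, 3-oxobutyl chain on C5). In the forward step the acid is activated, a nucleophilic amine forms an acyl ammonium whose enolate at C9 adds to the C8 ketone, and the C8 alkoxide closes onto the acyl ammonium to give the cis-fused β-lactone A6. In its favour, the four-membered ring forces O8 and C11 cis, which is exactly the required pattern. The lactone protects the tertiary alcohol and activates C11 at once, reduction would lead straight to 24 or to the aldehyde level, and no protecting groups are needed. Against it, an enantiopure ring A is again required. The enolate carbon C9 is next to the quaternary C10 and the acceptor is a methyl ketone, the two least favourable features for this closure. The lactone must form on the face of the axial C15, and β-lactones of tertiary alcohols lose CO2 on warming to give the C8=C9 alkene. On protecting-group economy and directness at C11 this alternative is stronger. The chosen route offers a ring-forming step whose endo and facial control are well understood, and it does not need a separate enantioselective ring A synthesis.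

Key step: step 12

Remark on starting material: 2, the ethylene ketal of 5-chloropentan-2-one, is taken as a purchasable compound.
Remark on tautomers: the enol written for 36 and its other keto–enol forms are treated as one compound.

## Steps

Step 1
Reactants: 1 isobutyronitrile; 2 2-(3-chloropropyl)-2-methyl-1,3-dioxolane
Product: 3 2,2-dimethyl-5-(2-methyl-1,3-dioxolan-2-yl)pentanenitrile
Conditions: LiN(iPr)2, THF, −78 °C; then 2, DMPU, −78 °C → rt
Reagents that add atoms: none
Why: Nitrile anion alkylation: lithiated isobutyronitrile is a small, strongly nucleophilic tertiary carbanion that displaces primary chloride cleanly; this forms C3–C4 and the quaternary C4, and the ketal keeps the future C10 carbonyl inert to base.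

Step 2
Reactants: 3 2,2-dimethyl-5-(2-methyl-1,3-dioxolan-2-yl)pentanenitrile
Product: 4 2,2-dimethyl-5-(2-methyl-1,3-dioxolan-2-yl)pentanal
Conditions: iBu2AlH (1.2 equiv), toluene, −78 → −20 °C; then aq. AcOH/NaOAc (pH 5), 0 °C
Reagents that add atoms: water, O
Why: iBu2AlH adds once to a nitrile to give an N-aluminio imine that is not reduced further; buffered hydrolysis releases the neopentyl aldehyde (future C5) without cleaving the dioxolane.

Step 3
Reactants: 4 2,2-dimethyl-5-(2-methyl-1,3-dioxolan-2-yl)pentanal; 5 triethyl phosphonoacetate
Product: 6 ethyl (2E)-4,4-dimethyl-7-(2-methyl-1,3-dioxolan-2-yl)hept-2-enoate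
Conditions: NaH, THF, 0 °C → rt
Reagents that add atoms: none
Why: Horner–Wadsworth–Emmons olefination of a non-enolisable α-quaternary aldehyde; the stabilised phosphonate and the bulky γ-carbon favour the (E)-enoate, which becomes the C5=C6 bond of the diene.

Step 4
Reactants: 6 ethyl (2E)-4,4-dimethyl-7-(2-methyl-1,3-dioxolan-2-yl)hept-2-enoate
Product: 8 (7E)-9-hydroxy-6,6-dimethylnon-7-en-2-one, via allylic alcohol ketal 7 (not isolated)
Conditions: iBu2AlH (2.5 equiv), CH2Cl2, −78 °C; then 1 M aq. HCl, THF, rt
Reagents that add atoms: water, O
Why: iBu2AlH reduces the enoate 1,2 to the allylic alcohol 7 and the dilute acid of the work-up hydrolyses the dioxolane; the primary allylic alcohol is stable to this acid and serves as a base-stable stand-in for the enal.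

Step 5
Reactants: 8 (7E)-9-hydroxy-6,6-dimethylnon-7-en-2-one; 5 triethyl phosphonoacetate
Product: 9 ethyl (2E,8E)-10-hydroxy-3,7,7-trimethyldeca-2,8-dienoate
Conditions: NaH (excess), THF, 0 °C → reflux; chromatographic removal of the (2Z) isomer
Reagents that add atoms: none
Why: Horner–Wadsworth–Emmons olefination of the methyl ketone, the only carbonyl present (the hydroxyl consumes one equivalent of base); the isomer with the chain trans to the ester should predominate and the minor (2Z) isomer is separable; this fixes the dienophile geometry that later places C11 cis to C15.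

Step 6
Reactants: 9 ethyl (2E,8E)-10-hydroxy-3,7,7-trimethyldeca-2,8-dienoate
Product: 10 ethyl (2E,8E)-3,7,7-trimethyl-10-oxodeca-2,8-dienoate
Conditions: MnO2, CH2Cl2, rt
Reagents that add atoms: none
Why: MnO2 oxidises allylic alcohols selectively and leaves the enoate and the alkene geometry untouched.

Step 7
Reactants: 11 benzyl vinyl ether; 12 ethyl diphenylphosphinite
Product: 14 [1-(benzyloxy)ethyl]diphenylphosphine oxide (racemic), via benzyl 1-chloroethyl ether 13 (not isolated)
Conditions: HCl (1.0 equiv, Et2O), CH2Cl2, −20 °C; then 12, 0 → 40 °C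
Reagents that add atoms: none
Why: Markovnikov addition of HCl to the vinyl ether gives the α-chloro ether 13, a very reactive partner for a Michaelis–Arbuzov reaction with the phosphinite; chloride then removes the ethyl group from the alkoxyphosphonium ion.

Step 8
Reactants: 14 [1-(benzyloxy)ethyl]diphenylphosphine oxide; 10 ethyl (2E,8E)-3,7,7-trimethyl-10-oxodeca-2,8-dienoate
Product: 15 ethyl (2E,8E,10S*,11R*)-11-(benzyloxy)-11-(diphenylphosphoryl)-10-hydroxy-3,7,7-trimethyldodeca-2,8-dienoate (racemic diastereomer)
Conditions: 14, LiN(iPr)2, THF, −78 °C; then 10, −78 °C; aq. NH4Cl; chromatographic separation of the two diastereomers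
Reagents that add atoms: none
Why: Horner–Wittig addition: lithiated 14 adds 1,2 to the aldehyde at −78 °C much faster than to the β,β-disubstituted enoate, and the lithium alkoxides do not eliminate, so the two racemic diastereomers can be separated; the (10S*,11R*) isomer is the one whose syn elimination puts the methyl group cis to C9.

Step 9
Reactants: 15 ethyl (2E,8E,10S*,11R*)-11-(benzyloxy)-11-(diphenylphosphoryl)-10-hydroxy-3,7,7-trimethyldodeca-2,8-dienoate
Product: 16 ethyl (2E,8E,10E)-11-(benzyloxy)-3,7,7-trimethyldodeca-2,8,10-trienoate
Conditions: NaH, DMF, 0 → 25 °C; chromatography on Et3N-treated silica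
Reagents that add atoms: none
Why: The sodium alkoxide attacks phosphorus and diphenylphosphinate leaves by a stereospecific syn elimination (second stage of the Horner–Wittig reaction), so a single adduct gives only the (10E)-enol ether, with benzyloxy trans to C9 (outside) and methyl inside.

Step 10
Reactants: 16 ethyl (2E,8E,10E)-11-(benzyloxy)-3,7,7-trimethyldodeca-2,8,10-trienoate
Product: 17 (2E,8E,10E)-11-(benzyloxy)-3,7,7-trimethyldodeca-2,8,10-trienoic acid
Conditions: LiOH, THF/MeOH/H2O, 40 °C; then AcOH to pH 5, 0 °C, rapid extraction
Reagents that add atoms: lithium hydroxide (LiOH), [Li+].[OH-]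
Why: Saponification; the dienol ether is stable to base, and the acid is liberated only at pH 5 and in the cold because 1-alkoxydienes hydrolyse in stronger aqueous acid.

Step 11
Reactants: 17 (2E,8E,10E)-11-(benzyloxy)-3,7,7-trimethyldodeca-2,8,10-trienoic acid; 18 (S)-4-benzyloxazolidin-2-one
Product: 20 (S)-4-benzyl-3-[(2E,8E,10E)-11-(benzyloxy)-3,7,7-trimethyldodeca-2,8,10-trienoyl]oxazolidin-2-one, via mixed pivalic anhydride 19 (not isolated)
Conditions: pivaloyl chloride, Et3N, THF, −20 °C; then 18, LiCl, −20 °C → rt
Reagents that add atoms: none
Why: Mixed-anhydride N-acylation of the oxazolidinone under LiCl/Et3N; the auxiliary attacks the enoyl carbonyl because the pivaloyl carbonyl is shielded by its tert-butyl group, and the basic medium spares the enol ether.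

Step 12
Reactants: 20 (S)-4-benzyl-3-[(2E,8E,10E)-11-(benzyloxy)-3,7,7-trimethyldodeca-2,8,10-trienoyl]oxazolidin-2-one
Product: 21 (S)-4-benzyl-3-[8β-(benzyloxy)drim-6-en-11-oyl]oxazolidin-2-one (5α-H; 9α-H; 10β-methyl; 8α-methyl)
Conditions: Me2AlCl (1.6 equiv), 2,6-di-tert-butyl-4-methylpyridine (0.2 equiv), CH2Cl2, −40 → 0 °C; aq. KNaC4H4O6
Reagents that add atoms: none
Why: Excess Me2AlCl turns the imide into a cationic chelate with both carbonyl oxygens on one aluminium and the enoyl unit held s-cis, which lowers the LUMO and makes C10 the electrophilic end; the 1-benzyloxydiene is the matched partner with C5 as its nucleophilic end, so the [4+2] addition is of normal electron demand and asynchronous, C5–C10 forming ahead of C8–C9. The closest known reaction type is the Me2AlCl-promoted intramolecular Diels–Alder reaction of (E,E,E)-trienoyl oxazolidinones to trans-fused bicycles; the β-methyl group on the dienophile and the inside methyl group on the diene terminus go beyond that precedent. Ring B is closed by the cycloaddition itself (C5–C10 are the six atoms of the pericyclic array) and ring A through the C1–C4 tether between C10 and C5, whose folding is helped by the gem-dimethyl group at C4. The C9/C10 relationship follows from suprafacial addition to the (2E)-alkene (C11 cis to C15), the C5/C10 relationship from the endo transition state with the tether exo (H5 trans to C15, trans-decalin), and C8 from the (10E)-enol ether, whose outside benzyloxy group ends cis to the endo C11 (8β-O, 8α-methyl). The absolute configuration comes from the benzyl group of the (S)-auxiliary, which covers one face of the chelated s-cis enoyl unit so that the diene adds to the si face of C9. The step needs endo over exo addition and one dienophile face; the chelate, the chair-like tether and the β-methyl group (which disfavours the s-trans enoyl conformer through A(1,3) strain) secure both. If bond formation becomes fully stepwise through an aluminium enolate and an oxocarbenium ion, closure at C8 must be faster than rotation about C7–C8 for the C8 configuration to survive.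

Step 13
Reactants: 21 (S)-4-benzyl-3-[8β-(benzyloxy)drim-6-en-11-oyl]oxazolidin-2-one
Product: 23 (S)-4-benzyl-3-(8β-hydroxydriman-11-oyl)oxazolidin-2-one, via saturated benzyl ether 22 (not isolated)
Conditions: H2 (1 atm), Pd/C, EtOAc, rt; then Pd(OH)2/C, EtOH, H2 (3 atm), rt
Reagents that add atoms: none
Why: Heterogeneous hydrogenation: the cis-disubstituted C6=C7 alkene is saturated first on Pd/C to give 22, after which the tertiary ether is no longer allylic and is cleaved only at the benzyl–oxygen bond; no stereocentre is formed and the C-benzyl group of the auxiliary is not touched.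

Step 14
Reactants: 23 (S)-4-benzyl-3-(8β-hydroxydriman-11-oyl)oxazolidin-2-one
Product: 24 drimane-8β,11-diol [(1S,2S,4aS,8aS)-1-(hydroxymethyl)-2,5,5,8a-tetramethyldecahydronaphthalen-2-ol]
Conditions: LiBH4, MeOH (1 equiv), THF, 0 °C → rt
Reagents that add atoms: none
Why: Reductive cleavage of an N-acyloxazolidinone with LiBH4; as with aldol adducts the neighbouring C8 hydroxyl, bound to boron, should deliver hydride to the exocyclic carbonyl, and the auxiliary is recovered; C9 is not affected.

Step 15
Reactants: 24 drimane-8β,11-diol
Product: 25 8β,11-bis(triethylsilyloxy)drimane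
Conditions: Et3SiOTf (3 equiv), 2,6-lutidine, CH2Cl2, −78 → 0 °C
Reagents that add atoms: triethylsilyl trifluoromethanesulfonate, CC[Si](CC)(CC)OS(=O)(=O)C(F)(F)F
Why: The silyl triflate silylates even the hindered axial tertiary alcohol; protecting both hydroxyls means no free β-hydroxy aldehyde (retro-aldol, dehydration) appears later.

Step 16
Reactants: 25 8β,11-bis(triethylsilyloxy)drimane
Product: 26 8β-(triethylsilyloxy)driman-11-al
Conditions: (COCl)2, DMSO, CH2Cl2, −78 → −40 °C; then Et3N, −78 → 0 °C
Reagents that add atoms: none
Why: Swern oxidation of a primary triethylsilyl ether: the chlorosulfonium reagent cleaves the unhindered primary silyl ether and oxidises it in the same flask, whereas the tertiary silyl ether is inert; the short, cold exposure to Et3N should not epimerise C9.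

Step 17
Reactants: 26 8β-(triethylsilyloxy)driman-11-al
Product: 27 11-(dibromomethylidene)-8β-(triethylsilyloxy)drimane (C9–C11H=C1'Br2)
Conditions: CBr4, PPh3, 2,6-lutidine, CH2Cl2, 0 °C
Reagents that add atoms: carbon tetrabromide, BrC(Br)(Br)Br
Why: First stage of the Corey–Fuchs homologation (Wittig reaction with the dibromomethylene ylide); it adds C1' under non-basic conditions, so the aldehyde cannot enolise towards C9 or lose the β-silyloxy group.

Step 18
Reactants: 28 diisopropyl squarate (3,4-diisopropoxycyclobut-3-ene-1,2-dione)
Product: 30 3-isopropoxycyclobut-3-ene-1,2-dione, via hydroxycyclobutenone 29 (not isolated)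
Conditions: LiAlH(OtBu)3, THF, −78 → −20 °C; then conc. HCl (cat.), CH2Cl2, rt
Reagents that add atoms: water, O
Why: The hindered hydride adds once to one carbonyl of the squarate; acid ionises the resulting allylic alcohol 29, water adds at the alkoxy-stabilised carbon and propan-2-ol is lost, a 1,3-carbonyl transposition that gives the semisquarate.

Step 19
Reactants: 27 11-(dibromomethylidene)-8β-(triethylsilyloxy)drimane; 30 3-isopropoxycyclobut-3-ene-1,2-dione
Product: 32 4-hydroxy-3-isopropoxy-4-{2-[8β-(triethylsilyloxy)-11-nordriman-9β-yl]ethynyl}cyclobut-2-en-1-one (carbinol epimers), via lithium acetylide 31 (not isolated)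
Conditions: n-BuLi (2.1 equiv), THF, −78 → −20 °C; then 30, −78 °C; aq. NH4Cl
Reagents that add atoms: none
Why: Second stage of the Corey–Fuchs sequence gives the acetylide 31, which adds to the more electrophilic carbonyl of 30, the one next to the isopropoxy-bearing carbon (the other is a vinylogous ester); the new carbinol centre forms as a mixture, which does not matter because it becomes C5'=O.

Step 20
Reactants: 32 4-hydroxy-3-isopropoxy-4-{2-[8β-(triethylsilyloxy)-11-nordriman-9β-yl]ethynyl}cyclobut-2-en-1-one
Product: 33 4-isopropoxy-2-{(E)-[8β-(triethylsilyloxy)-11-nordriman-9β-yl]methylidene}cyclopent-4-ene-1,3-dione (C2'=O; C3'–H; C4'–OiPr; C5'=O; C9 cis to C2')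
Conditions: Pd(O2CCF3)2 (5 mol %), THF, rt
Reagents that add atoms: none
Why: Palladium-catalysed ring expansion of a 4-alkynyl-4-hydroxycyclobutenone: divalent palladium activates the alkyne, the acyl carbon (future C2') migrates to C1' anti to the metal while the carbinol becomes C5'=O, and protonolysis of the vinyl–palladium bond with retention leaves C9 cis to C2', the geometry of 36.

Step 21
Reactants: 33 4-isopropoxy-2-{(E)-[8β-(triethylsilyloxy)-11-nordriman-9β-yl]methylidene}cyclopent-4-ene-1,3-dione
Product: 34 (4S)-4-hydroxy-3-isopropoxy-5-{(Z)-[8β-(triethylsilyloxy)-11-nordriman-9β-yl]methylidene}cyclopent-2-en-1-one (the 5'S alcohol; alkene geometry unchanged, C9 cis to C2')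
Conditions: 2-methyl-CBS-oxazaborolidine (0.5 equiv, the enantiomer that delivers 5'S), catecholborane, toluene, −78 °C
Reagents that add atoms: none
Why: CBS reduction: C5'=O is the only carbonyl that is not deactivated as a vinylogous ester and is not screened by C9; the catalyst should bind the lone pair away from the isopropoxy-bearing C4', and its configuration is chosen so that it delivers hydride to the face that gives the 5'S alcohol; this is reagent control because the decalin is too remote, and both enantiomers of the catalyst are available.

Step 22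
Reactants: 34 (4S)-4-hydroxy-3-isopropoxy-5-{(Z)-[8β-(triethylsilyloxy)-11-nordriman-9β-yl]methylidene}cyclopent-2-en-1-one
Product: 35 (4R)-4-chloro-3-isopropoxy-5-{(E)-[8β-(triethylsilyloxy)-11-nordriman-9β-yl]methylidene}cyclopent-2-en-1-one (the 5'R chloride)
Conditions: PPh3, hexachloroacetone, CH2Cl2, −20 → 0 °C
Reagents that add atoms: hexachloroacetone, ClC(Cl)(Cl)C(=O)C(Cl)(Cl)Cl
Why: Appel-type chlorination: chloride displaces the alkoxyphosphonium group with inversion (SN2) to give 5'R; C5' has no β-hydrogen, so elimination is impossible, allylic transposition would create a cyclopentadienone on one flank and is electronically mismatched on the enol-ether flank, and the low chloride concentration limits chloride exchange.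

Step 23
Reactants: 35 (4R)-4-chloro-3-isopropoxy-5-{(E)-[8β-(triethylsilyloxy)-11-nordriman-9β-yl]methylidene}cyclopent-2-en-1-one
Product: 36 (5R)-5-chloro-3-hydroxy-4-{(E)-[(1R,2S,4aS,8aS)-2-hydroxy-2,5,5,8a-tetramethyldecahydronaphthalen-1-yl]methylidene}cyclopent-2-en-1-one (CNP0279879.2)
Conditions: 2 M aq. HCl, THF, 0 °C → rt
Reagents that add atoms: water, O
Why: Aqueous acid hydrolyses the vinylogous ester by addition of water at C4' and loss of propan-2-ol, and cleaves the silyl ether at silicon; C5' is then α to a carbonyl and does not ionise, and the mild temperature should spare the tertiary C8 alcohol.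

## Compound list

1 | isobutyronitrile | CC(C)C#N | starting material
2 | 2-(3-chloropropyl)-2-methyl-1,3-dioxolane | CC1(CCCCl)OCCO1 | starting material
3 | 2,2-dimethyl-5-(2-methyl-1,3-dioxolan-2-yl)pentanenitrile | CC1(CCCC(C)(C)C#N)OCCO1 | intermediate
4 | 2,2-dimethyl-5-(2-methyl-1,3-dioxolan-2-yl)pentanal | CC1(CCCC(C)(C)C=O)OCCO1 | intermediate
5 | triethyl phosphonoacetate | CCOC(=O)CP(=O)(OCC)OCC | starting material
6 | ethyl (2E)-4,4-dimethyl-7-(2-methyl-1,3-dioxolan-2-yl)hept-2-enoate | CCOC(=O)/C=C/C(C)(C)CCCC1(C)OCCO1 | intermediate
7 | (2E)-4,4-dimethyl-7-(2-methyl-1,3-dioxolan-2-yl)hept-2-en-1-ol | OC/C=C/C(C)(C)CCCC1(C)OCCO1 | intermediate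
8 | (7E)-9-hydroxy-6,6-dimethylnon-7-en-2-one | CC(=O)CCCC(C)(C)/C=C/CO | intermediate
9 | ethyl (2E,8E)-10-hydroxy-3,7,7-trimethyldeca-2,8-dienoate | CCOC(=O)/C=C(\C)CCCC(C)(C)/C=C/CO | intermediate
10 | ethyl (2E,8E)-3,7,7-trimethyl-10-oxodeca-2,8-dienoate | CCOC(=O)/C=C(\C)CCCC(C)(C)/C=C/C=O | intermediate
11 | benzyl vinyl ether | C=COCc1ccccc1 | starting material
12 | ethyl diphenylphosphinite | CCOP(c1ccccc1)c1ccccc1 | starting material
13 | benzyl 1-chloroethyl ether (racemic) | CC(Cl)OCc1ccccc1 | intermediate
14 | [1-(benzyloxy)ethyl]diphenylphosphine oxide (racemic) | CC(OCc1ccccc1)P(=O)(c1ccccc1)c1ccccc1 | intermediate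
15 | ethyl (2E,8E,10S*,11R*)-11-(benzyloxy)-11-(diphenylphosphoryl)-10-hydroxy-3,7,7-trimethyldodeca-2,8-dienoate (racemic; one enantiomer drawn) | CCOC(=O)/C=C(\C)CCCC(C)(C)/C=C/[C@H](O)[C@](C)(OCc1ccccc1)P(=O)(c1ccccc1)c1ccccc1 | intermediate
16 | ethyl (2E,8E,10E)-11-(benzyloxy)-3,7,7-trimethyldodeca-2,8,10-trienoate | CCOC(=O)/C=C(\C)CCCC(C)(C)/C=C/C=C(\C)OCc1ccccc1 | intermediate
17 | (2E,8E,10E)-11-(benzyloxy)-3,7,7-trimethyldodeca-2,8,10-trienoic acid | OC(=O)/C=C(\C)CCCC(C)(C)/C=C/C=C(\C)OCc1ccccc1 | intermediate
18 | (S)-4-benzyloxazolidin-2-one | O=C1N[C@@H](Cc2ccccc2)CO1 | starting material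
19 | (2E,8E,10E)-11-(benzyloxy)-3,7,7-trimethyldodeca-2,8,10-trienoic pivalic anhydride | CC(C)(C)C(=O)OC(=O)/C=C(\C)CCCC(C)(C)/C=C/C=C(\C)OCc1ccccc1 | intermediate
20 | (S)-4-benzyl-3-[(2E,8E,10E)-11-(benzyloxy)-3,7,7-trimethyldodeca-2,8,10-trienoyl]oxazolidin-2-one | O=C(N1C(=O)OC[C@@H]1Cc1ccccc1)/C=C(\C)CCCC(C)(C)/C=C/C=C(\C)OCc1ccccc1 | intermediate
21 | (S)-4-benzyl-3-[8β-(benzyloxy)drim-6-en-11-oyl]oxazolidin-2-one | CC1(C)CCC[C@]2(C)[C@@H](C(=O)N3C(=O)OC[C@@H]3Cc4ccccc4)[C@@](C)(OCc5ccccc5)C=C[C@@H]12 | intermediate
22 | (S)-4-benzyl-3-[8β-(benzyloxy)driman-11-oyl]oxazolidin-2-one | CC1(C)CCC[C@]2(C)[C@@H](C(=O)N3C(=O)OC[C@@H]3Cc4ccccc4)[C@@](C)(OCc5ccccc5)CC[C@@H]12 | intermediate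
23 | (S)-4-benzyl-3-(8β-hydroxydriman-11-oyl)oxazolidin-2-one | CC1(C)CCC[C@]2(C)[C@@H](C(=O)N3C(=O)OC[C@@H]3Cc4ccccc4)[C@@](C)(O)CC[C@@H]12 | intermediate
24 | drimane-8β,11-diol | CC1(C)CCC[C@]2(C)[C@@H](CO)[C@@](C)(O)CC[C@@H]12 | intermediate
25 | 8β,11-bis(triethylsilyloxy)drimane | CC1(C)CCC[C@]2(C)[C@@H](CO[Si](CC)(CC)CC)[C@@](C)(O[Si](CC)(CC)CC)CC[C@@H]12 | intermediate
26 | 8β-(triethylsilyloxy)driman-11-al | CC1(C)CCC[C@]2(C)[C@@H](C=O)[C@@](C)(O[Si](CC)(CC)CC)CC[C@@H]12 | intermediate
27 | 11-(dibromomethylidene)-8β-(triethylsilyloxy)drimane | CC1(C)CCC[C@]2(C)[C@@H](C=C(Br)Br)[C@@](C)(O[Si](CC)(CC)CC)CC[C@@H]12 | intermediate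
28 | diisopropyl squarate | CC(C)OC1=C(OC(C)C)C(=O)C1=O | starting material
29 | 4-hydroxy-2,3-diisopropoxycyclobut-2-en-1-one (racemic) | CC(C)OC1=C(OC(C)C)C(O)C1=O | intermediate
30 | 3-isopropoxycyclobut-3-ene-1,2-dione | CC(C)OC1=CC(=O)C1=O | intermediate
31 | lithium 2-[8β-(triethylsilyloxy)-11-nordriman-9β-yl]acetylide | CC1(C)CCC[C@]2(C)[C@@H](C#C[Li])[C@@](C)(O[Si](CC)(CC)CC)CC[C@@H]12 | intermediate
32 | 4-hydroxy-3-isopropoxy-4-{2-[8β-(triethylsilyloxy)-11-nordriman-9β-yl]ethynyl}cyclobut-2-en-1-one (carbinol epimers) | CC1(C)CCC[C@]2(C)[C@@H](C#CC3(O)C(=O)C=C3OC(C)C)[C@@](C)(O[Si](CC)(CC)CC)CC[C@@H]12 | intermediate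
33 | 4-isopropoxy-2-{(E)-[8β-(triethylsilyloxy)-11-nordriman-9β-yl]methylidene}cyclopent-4-ene-1,3-dione | CC1(C)CCC[C@]2(C)[C@@H](/C=C3\C(=O)C=C(OC(C)C)C3=O)[C@@](C)(O[Si](CC)(CC)CC)CC[C@@H]12 | intermediate
34 | (4S)-4-hydroxy-3-isopropoxy-5-{(Z)-[8β-(triethylsilyloxy)-11-nordriman-9β-yl]methylidene}cyclopent-2-en-1-one | CC1(C)CCC[C@]2(C)[C@@H](/C=C3\C(=O)C=C(OC(C)C)[C@H]3O)[C@@](C)(O[Si](CC)(CC)CC)CC[C@@H]12 | intermediate
35 | (4R)-4-chloro-3-isopropoxy-5-{(E)-[8β-(triethylsilyloxy)-11-nordriman-9β-yl]methylidene}cyclopent-2-en-1-one | CC1(C)CCC[C@]2(C)[C@@H](/C=C3\C(=O)C=C(OC(C)C)[C@@H]3Cl)[C@@](C)(O[Si](CC)(CC)CC)CC[C@@H]12 | intermediate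
36 | (5R)-5-chloro-3-hydroxy-4-{(E)-[(1R,2S,4aS,8aS)-2-hydroxy-2,5,5,8a-tetramethyldecahydronaphthalen-1-yl]methylidene}cyclopent-2-en-1-one | CC1(C)CCC[C@]2(C)[C@@H](/C=C3\C(O)=CC(=O)[C@@H]3Cl)[C@@](C)(O)CC[C@@H]12 | target

## Step count and least certain steps

Total: 23 steps. Longest linear sequence: 21 steps (steps 1–6, 8–17 and 19–23); steps 7 and 18 prepare the side components 14 and 30.

Step 12 (key step). The most likely failure is that the cycloaddition stalls or diverts. The methyl group on the inside of C8 makes the s-cis diene conformation costly, and the Lewis acid can meanwhile cause hydrolysis or oligomerisation of the enol ether. Fully stepwise bond formation would lose the C8 configuration, and the tertiary allylic ether of the product can ionise. The fallback removes the inside methyl group and introduces C12 afterwards; it sets out from 10 and comes back at 25.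
- Arbuzov reaction of benzyl chloromethyl ether with 12 gives (benzyloxymethyl)diphenylphosphine oxide F1.
- Its lithium derivative adds to 10 to give, after separation, the (10S*,11R*) hydroxy phosphine oxide F2, and NaH eliminates this to the (10E)-enol ether ester F3.
- Saponification gives acid F4, pivaloyl chloride gives the mixed anhydride F5, and acylation of 18 gives imide F6. Its diene terminus carries only the outside benzyloxy group, the substitution pattern for which this cycloaddition is established.
- Me2AlCl gives the 12-nor cycloadduct F7 (8β-benzyloxy, 8α-H). Hydrogenation gives the saturated ether F8 and then hydroxy imide F9, and LiBH4 gives 12-nordrimane-8β,11-diol F10.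
- Et3SiCl/imidazole silylates the primary hydroxyl to the mono-silyl ether F11, and Dess–Martin periodinane gives ketone F12.
- MeLi/CeCl3 adds to C8 from the α face, opposite the axial C15, to give 11-(triethylsilyloxy)driman-8β-ol F13; Et3SiOTf then gives 25.

Step 22. The most likely failure is loss of configuration at C5', either through ionisation of the activated alcohol (the carbon is doubly allylic) or through exchange of the product chloride with free chloride. The fallback gives up stereospecificity and relies on separation with recycling; it sets out from 34 and returns at 35. The same chlorination is accepted as giving 35 together with its C5' epimer, the (5'S)-chloride F19. The two are diastereomers and are separated by preparative HPLC. F19 is stirred with Bu4NCl in acetone, where degenerate SN2 exchange re-equilibrates C5', and the mixture is separated again.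

Step 21. The most likely failure is poor facial discrimination, because both carbons flanking C5'=O are sp2 and differ only in their remote substituents; reduction at C2' or conjugate reduction could also compete. The fallback uses substrate-independent reduction followed by correction; it sets out from 33 and returns at 34. NaBH4/CeCl3·7H2O in MeOH at −78 °C gives 34 together with its epimer, the (5'R)-alcohol F17. After separation, F17 is inverted by a Mitsunobu reaction with chloroacetic acid (PPh3, diisopropyl azodicarboxylate) to the (5'S)-chloroacetate F18, and thiourea/NaHCO3 removes the chloroacetyl group to give 34.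

Step 20. The most likely failure is erosion of the alkylidene geometry after the ring expansion. The trifluoroacetic acid formed in the cycle, or reversible addition to the Michael acceptor, can isomerise the C11=C1' bond, and the two isomers are close in energy because a carbonyl flanks C1' on both sides. Migration of the vinyl instead of the acyl carbon is a second possibility. The fallback uses the ring expansion only for constitution and sets the geometry by photochemical recycling; it sets out from 32 and returns at 33. The expansion then gives 33 together with its (11Z) isomer F16 (C9 cis to C5'). After separation F16 is irradiated at 365 nm to a photostationary mixture of both isomers and separated again, so the material is funnelled to 33.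

Step 14. The most likely failure is hydride attack at the ring carbonyl of the auxiliary, since the acyl group lies between two fully substituted carbons, or retro-aldol opening of ring B through the C8 alkoxide. The fallback avoids both the hydride cleavage and the free alkoxide; it sets out from 23 and returns at 26. Me3Al/MeONHMe·HCl transaminates the β-hydroxy imide to the Weinreb amide F14, with the aluminium alkoxide at C8 directing the amine to the exocyclic carbonyl. Et3SiOTf gives the silyl ether F15, and iBu2AlH reduces this to 26, replacing steps 14–16.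

## Further compounds

F1 | step 12 | (benzyloxymethyl)diphenylphosphine oxide | O=P(COCc1ccccc1)(c1ccccc1)c1ccccc1
F2 | step 12 | ethyl (2E,8E,10S*,11R*)-11-(benzyloxy)-11-(diphenylphosphoryl)-10-hydroxy-3,7,7-trimethylundeca-2,8-dienoate (racemic) | CCOC(=O)/C=C(\C)CCCC(C)(C)/C=C/[C@H](O)[C@H](OCc1ccccc1)P(=O)(c1ccccc1)c1ccccc1
F3 | step 12 | ethyl (2E,8E,10E)-11-(benzyloxy)-3,7,7-trimethylundeca-2,8,10-trienoate | CCOC(=O)/C=C(\C)CCCC(C)(C)/C=C/C=C/OCc1ccccc1
F4 | step 12 | (2E,8E,10E)-11-(benzyloxy)-3,7,7-trimethylundeca-2,8,10-trienoic acid | OC(=O)/C=C(\C)CCCC(C)(C)/C=C/C=C/OCc1ccccc1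
F5 | step 12 | (2E,8E,10E)-11-(benzyloxy)-3,7,7-trimethylundeca-2,8,10-trienoic pivalic anhydride | CC(C)(C)C(=O)OC(=O)/C=C(\C)CCCC(C)(C)/C=C/C=C/OCc1ccccc1
F6 | step 12 | (S)-4-benzyl-3-[(2E,8E,10E)-11-(benzyloxy)-3,7,7-trimethylundeca-2,8,10-trienoyl]oxazolidin-2-one | O=C(N1C(=O)OC[C@@H]1Cc1ccccc1)/C=C(\C)CCCC(C)(C)/C=C/C=C/OCc1ccccc1
F7 | step 12 | (S)-4-benzyl-3-[8β-(benzyloxy)-12-nordrim-6-en-11-oyl]oxazolidin-2-one | CC1(C)CCC[C@]2(C)[C@@H](C(=O)N3C(=O)OC[C@@H]3Cc4ccccc4)[C@@H](OCc5ccccc5)C=C[C@@H]12
F8 | step 12 | (S)-4-benzyl-3-[8β-(benzyloxy)-12-nordriman-11-oyl]oxazolidin-2-one | CC1(C)CCC[C@]2(C)[C@@H](C(=O)N3C(=O)OC[C@@H]3Cc4ccccc4)[C@@H](OCc5ccccc5)CC[C@@H]12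
F9 | step 12 | (S)-4-benzyl-3-(8β-hydroxy-12-nordriman-11-oyl)oxazolidin-2-one | CC1(C)CCC[C@]2(C)[C@@H](C(=O)N3C(=O)OC[C@@H]3Cc4ccccc4)[C@@H](O)CC[C@@H]12
F10 | step 12 | 12-nordrimane-8β,11-diol | CC1(C)CCC[C@]2(C)[C@@H](CO)[C@@H](O)CC[C@@H]12
F11 | step 12 | 11-(triethylsilyloxy)-12-nordriman-8β-ol | CC1(C)CCC[C@]2(C)[C@@H](CO[Si](CC)(CC)CC)[C@@H](O)CC[C@@H]12
F12 | step 12 | 11-(triethylsilyloxy)-12-nordriman-8-one | CC1(C)CCC[C@]2(C)[C@@H](CO[Si](CC)(CC)CC)C(=O)CC[C@@H]12
F13 | step 12 | 11-(triethylsilyloxy)driman-8β-ol | CC1(C)CCC[C@]2(C)[C@@H](CO[Si](CC)(CC)CC)[C@@](C)(O)CC[C@@H]12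
F14 | step 14 | 8β-hydroxy-N-methoxy-N-methyldriman-11-amide | CC1(C)CCC[C@]2(C)[C@@H](C(=O)N(C)OC)[C@@](C)(O)CC[C@@H]12
F15 | step 14 | N-methoxy-N-methyl-8β-(triethylsilyloxy)driman-11-amide | CC1(C)CCC[C@]2(C)[C@@H](C(=O)N(C)OC)[C@@](C)(O[Si](CC)(CC)CC)CC[C@@H]12
F16 | step 20 | 4-isopropoxy-2-{(Z)-[8β-(triethylsilyloxy)-11-nordriman-9β-yl]methylidene}cyclopent-4-ene-1,3-dione | CC1(C)CCC[C@]2(C)[C@@H](/C=C3/C(=O)C=C(OC(C)C)C3=O)[C@@](C)(O[Si](CC)(CC)CC)CC[C@@H]12
F17 | step 21 | (4R)-4-hydroxy-3-isopropoxy-5-{(Z)-[8β-(triethylsilyloxy)-11-nordriman-9β-yl]methylidene}cyclopent-2-en-1-one | CC1(C)CCC[C@]2(C)[C@@H](/C=C3\C(=O)C=C(OC(C)C)[C@@H]3O)[C@@](C)(O[Si](CC)(CC)CC)CC[C@@H]12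
F18 | step 21 | (1S)-2-isopropoxy-4-oxo-5-{(Z)-[8β-(triethylsilyloxy)-11-nordriman-9β-yl]methylidene}cyclopent-2-en-1-yl chloroacetate | CC1(C)CCC[C@]2(C)[C@@H](/C=C3\C(=O)C=C(OC(C)C)[C@H]3OC(=O)CCl)[C@@](C)(O[Si](CC)(CC)CC)CC[C@@H]12
F19 | step 22 | (4S)-4-chloro-3-isopropoxy-5-{(E)-[8β-(triethylsilyloxy)-11-nordriman-9β-yl]methylidene}cyclopent-2-en-1-one | CC1(C)CCC[C@]2(C)[C@@H](/C=C3\C(=O)C=C(OC(C)C)[C@H]3Cl)[C@@](C)(O[Si](CC)(CC)CC)CC[C@@H]12
A1 | alternative 1 | (5E)-4-(tert-butyldimethylsilyloxy)-1,1-dichloro-6-[8β-(triethylsilyloxy)-11-nordriman-9β-yl]hex-5-en-2-one | CC1(C)CCC[C@]2(C)[C@@H](/C=C/[C@@H](O[Si](C)(C)C(C)(C)C)CC(=O)C(Cl)Cl)[C@@](C)(O[Si](CC)(CC)CC)CC[C@@H]12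
A2 | alternative 1 | 2-chloro-3-{chloro[8β-(triethylsilyloxy)-11-nordriman-9β-yl]methyl}-4-(tert-butyldimethylsilyloxy)cyclopentanone (C11 epimers) | CC1(C)CCC[C@]2(C)[C@@H](C(Cl)[C@@H]3[C@@H](O[Si](C)(C)C(C)(C)C)CC(=O)[C@@H]3Cl)[C@@](C)(O[Si](CC)(CC)CC)CC[C@@H]12
A3 | alternative 2 | methyl 2-[2-(2-iodoethyl)-1,3,3-trimethylcyclohexyl]-3-oxobutanoate (C5 and C10 as in 36) | CC1(C)CCC[C@](C)(C(C(C)=O)C(=O)OC)[C@H]1CCI
A4 | alternative 2 | methyl 8β-hydroxydriman-11-oate | CC1(C)CCC[C@]2(C)[C@@H](C(=O)OC)[C@@](C)(O)CC[C@@H]12
A5 | alternative 3 | 2-[1,3,3-trimethyl-2-(3-oxobutyl)cyclohexyl]acetic acid (C5 and C10 as in 36) | CC1(C)CCC[C@](C)(CC(O)=O)[C@H]1CCC(C)=O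
A6 | alternative 3 | 8β-hydroxydriman-11-oic acid 11,8-lactone | CC1(C)CCC[C@]2(C)[C@@H](C3=O)[C@@](C)(O3)CC[C@@H]12
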